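## Analysis of the target

The target 29 consists of two 4-aryl-3,4-dihydrocoumarins (chroman-2-ones) joined by a C3–C3′ single bond. Ring A (unprimed half) is a 5,7-dihydroxybenzene fused to its lactone. Ring B (primed half) is a fully substituted benzene with hydroxyls on C5′, C6′, C7′ and C8′, the lactone oxygen on C8a′ and C4′ on C4a′; each C4 carries a 4-hydroxyphenyl group. The four stereocentres are contiguous, C4–C3–C3′–C4′, with configuration (3S,4R,3′S,4′R): in each lactone the C4 aryl group and the C3–C3′ bond are cis, and apart from the arene oxygenation the halves are related by a twofold axis through C3–C3′. C3 and C3′ are α to aryl ester carbonyls in the less stable cis arrangement and are lost by any enolisation, whereas C4 and C4′ cannot enolise. The aryl ester lactones are opened by base and nucleophiles, and the 1,2,3,4-tetrahydroxybenzene of ring B is oxidised to quinones by air, fastest in base. The difficulty is threefold: the unequal oxygenation of rings A and B forbids a symmetric dimerisation, two of the four contiguous centres are labile, and the hexasubstituted, pentaoxygenated ring B cannot be reached by regioselective oxidation of a simpler arene. The strategy rests on ring B itself: the oxygens on C5′ and C8′ are para (a hydroquinone), flanked by oxygens on C6′ and C7′ and fused at C8a′–C4a′ to an oxygen heterocycle, which is the pattern that ring expansion of a squarate-derived 4-alkenyl-4-hydroxycyclobutenone delivers.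

## Retrosynthetic reasoning

29 ⇒ 28. The eight O–CH3 bonds are cut last. Methyl ethers pass an organolithium, a thermolysis near 140 °C, two enolate steps and an ozonolysis unchanged; six of the eight arrive in commercial materials (1, 4, 20, 21) and the other two are added in a single methylation. The forward step must cleave eight aryl methyl ethers with a boron trihalide without enolising C3 or C3′; the aryl ester lactones are tolerated because they hold no alkyl–oxygen bond.

28 ⇒ 19 + 25. The ring A lactone is cut at C3–C4 and O1–C2. Ring A, an ordinary dioxygenated phenol unit, can then enter as the o-quinone methide 26 (stored as sulfone 25), while the C3–C3′ bond already exists in aldehyde 19 as the bond from C3′ to its CH2CHO arm. A cut at C3–C3′ would instead require joining two lactone α-carbons of like polarity. The forward carbene-catalysed annulation through enolate 27 must form C3–C4 and the lactone, set C3 and C4 cis in the (3S,4R) sense, and leave C3′ alone.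

19 ⇒ 17 ⇒ 15 ⇒ 12 + 13. The aldehyde carbon (future C2) and its CH2 (future C3) are traced to an allyl group on C3′: alkene cleavage of 17, and before it the C3′–C3 bond by alkylation of enolate 14 with 13. Alkylation can only occur anti to the C4′ aryl group and gives the trans lactone 15, so the centre is inverted through enolate 16 by kinetic protonation. The inversion is placed on the monolactone, not after the coupling, because in 28 the C3 and C3′ hydrogens are equally acidic and could not be addressed separately.

12 ⇒ 11 ⇒ 10 ⇒ 9. The lactone carbonyl C2′ is traced through lactol 11 to the ethyl acetal carbon of 10, and two of the ring B methyl ethers to the free hydroquinone 9. The carbonyl is held as an acetal until here because an aryl ester would not survive the organolithium step, and the acetal is what the first step supplies. None of these operations touches C4′.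

9 ⇒ 6 (key disconnection). Ring B is cut at C4a′–C5′ and traced through dienone 8 and dienylketene 7 to cyclobutenone 6. C5′, C6′, C7′ and C8′ are the four squarate carbons; C8a′ and C4a′ are C6 and C5 of a dihydropyran. The cut replaces the uncontrollable oxidation of an electron-rich arene by a ring synthesis in which each carbon arrives with its substituent. One ring and one C–C bond are gained and no stereocentre is needed. The forward reaction must open the four-membered ring with the hydroxyl turning outward, close onto pyran C5, and preserve C4′ and the acetal.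

6 ⇒ 3 + 4. The bond between pyran C6 and the carbinol carbon is cut to alkenyllithium 5 and dimethyl squarate 4; 5 comes from 3 by deprotonation of the enol ether C–H. The forward step must metalate C6 and not the benzylic, allylic C4–H (the future C4′), and add only once to 4.

3 ⇒ 1 + 2. The dihydropyran is cut at O1–C2 and C3–C4 (pyran numbering) to oxadiene 1 and enol ether 2. One catalytic asymmetric cycloaddition supplies the C4 stereocentre (future C4′), the enol ether needed for metalation and ring expansion, and the acetal carbon that becomes C2′.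

25 ⇒ 23 ⇒ 20 + 21. The sulfone is traced to benzhydrol 23 (C–S bond, made in acid through the benzhydryl cation 24) and on to aldehyde 20 and Grignard reagent 21 (aryl–carbinol bond). The carbinol centre needs no control because it is trigonal in cation 24 and again in the methide 26.

## Alternatives that were turned down

Alternative 1: Here C3–C3′ and, temporarily, C4–C4′ are traced to a head-to-head [2+2] photodimer of the cinnamoyl imidazole A2. The forward key step is a sensitised, chiral-acid-controlled dimerisation to the all-trans cyclobutane A1. The strained C4–C4′ bond, flanked by two anisyl groups, would then be cleaved oxidatively, each benzylic terminus arylated by a phenol (ring A at one end, ring B at the other), and the acyl groups transferred to those phenols.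
- For: C3–C3′ and both its stereocentres come from one catalytic step on a one-step substrate. On this bond and on step count it is stronger than the chosen route, which needs allylation, inversion, cleavage and annulation.
- Against: A1 has twofold symmetry and the target has not, so two identical termini must accept two different arenes. The ring opening passes through planar benzylic cations, so C4 and C4′ are controlled only by their neighbours and most likely trans. The ring B nucleophile is a tetraalkoxyphenol that still has to be made and is more easily oxidised than the cyclobutane bond.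
- Comparison: the chosen route is longer but differentiates the halves by construction, sets C4′ and C4 in separate catalyst-controlled steps, and actually builds ring B.

Alternative 2: Both lactones are cut at once (C3–C4, C3′–C4′ and both acyl–oxygen bonds), giving the unsymmetrical diaryl succinate A4 whose aryl groups are the ring A and ring B phenols carrying quinone methides. In the forward key step a chiral isothiourea is acylated by one aryl ester, its ammonium enolate adds to the quinone methide of the released aryloxide, the phenoxide relactonises, and the cycle repeats at the other end to give A3.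
- For: the C3–C3′ bond is bought; four bonds, two rings and four stereocentres form in one operation; the 4-hydroxyphenyl groups emerge free. It is clearly stronger on convergence and length.
- Against: the enolate precursor is an unactivated alkyl ester CH2. The second cycle must enolise a hindered position beside new stereocentres and again deliver cis, a double stereodifferentiation under one catalyst. The labile cis centres sit in a medium of amine and aryloxide, and quinone methides without blocking groups oligomerise. Above all, the ring B phenol of A4 is again the pentaoxygenated arene, so the hardest ring is presupposed.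
- Comparison: the chosen route is longer but builds ring B and keeps each pair of stereocentres separately controllable.

Alternative 3: Ring A is cut at C5–C6 and C8–C8a. In the forward key step the malonyl dichloride A6 doubly C-acylates the magnesium enolate of A7 (Claisen, then Dieckmann), the ring aromatises and the new ortho hydroxyl lactonises onto the C2 ester to give A5.
- For: ring A regiochemistry is fixed by construction, and C4 would come from a dependable asymmetric conjugate addition on the way to A6. On C4 it is at least as strong as the carbene annulation, whose facial outcome is harder to predict.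
- Against: ring A is the ordinary ring and enters the chosen route as commercial 20. The esters at C6 and C8 of A5 are extraneous and need hydrolysis and decarboxylation that threaten the lactone. A6 has an acidic malonyl hydrogen and can lose C4 by retro-Michael reaction. Ring B, C3–C3′ and C3 are not addressed.
- Comparison: the alternative spends a de novo ring synthesis on the wrong ring; the chosen strategy applies the same idea to ring B, where no purchasable arene exists.

Key step: step 3

Assumption: CrCl(L) from (1S,2R)-aminoindanol is taken to give (4S)-3 and the (5aS,10bR) triazolium salt to give the (3S,4R) ring A lactone; if either sense is opposite, the antipodal catalyst is used with no other change.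

## Route

Step 1
Reactants: 1 (E)-3-(4-methoxyphenyl)prop-2-enal; 2 ethyl vinyl ether
Product: 3 (2S,4S)-2-ethoxy-4-(4-methoxyphenyl)-3,4-dihydro-2H-pyran
Conditions: CrCl(L) (5 mol %; L = dianion of 2-(1-adamantyl)-6-{[(1S,2R)-2-hydroxyindan-1-yl]iminomethyl}-4-methylphenol), 4 Å MS, 2 (10 equiv, neat), rt
Reagents that add atoms: none
Why: Catalytic asymmetric inverse-electron-demand hetero-Diels–Alder reaction: the trivalent chromium Lewis acid binds the aldehyde oxygen of the s-cis enal and the vinyl ether adds endo, placing OEt cis to the aryl group. The ligand selects the diene face and so sets C4 (S), the future C4′; the acetal centre is removed later and need not be pure.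

Step 2
Reactants: 3 (2S,4S)-2-ethoxy-4-(4-methoxyphenyl)-3,4-dihydro-2H-pyran; 4 dimethyl squarate
Product: 6 4-[(2S,4S)-2-ethoxy-4-(4-methoxyphenyl)-3,4-dihydro-2H-pyran-6-yl]-4-hydroxy-2,3-dimethoxycyclobut-2-en-1-one (both carbinol epimers), via pyranyllithium 5 (not isolated)
Conditions: t-BuLi (1.2 equiv), THF, −78 → −30 °C; cannulate into 4 (1.3 equiv), THF, −78 °C; aq NH4Cl, −78 °C
Reagents that add atoms: none
Why: Alkoxy-directed deprotonation of the enol ether C6–H, as for 3,4-dihydro-2H-pyran and glycals, gives alkenyllithium 5, which adds 1,2 to one carbonyl of 4; inverse addition at −78 °C prevents a second addition. The tertiary C4–H, flanked by an electron-rich arene and an enol ether, is kinetically slower to remove, so C4 should be retained; the new carbinol centre is uncontrolled and is erased in step 3.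

Step 3
Reactants: 6 4-[(2S,4S)-2-ethoxy-4-(4-methoxyphenyl)-3,4-dihydro-2H-pyran-6-yl]-4-hydroxy-2,3-dimethoxycyclobut-2-en-1-one
Product: 9 (2S,4R)-2-ethoxy-6,7-dimethoxy-4-(4-methoxyphenyl)-3,4-dihydro-2H-chromene-5,8-diol, via dienylketene 7 (not isolated), via cyclohexadienone 8 (not isolated)
Conditions: degassed p-xylene (0.02 M), 138 °C, Ar, 1–2 h
Reagents that add atoms: none
Why: Heating opens the cyclobutenone by a conrotatory 4π electrocyclic reaction in which the hydroxyl, the stronger donor on the sp3 carbon, rotates outward, so the pyranyl group turns inward and the (3Z)-dienylketene 7 results. The enol ether carbon C5 of the pyran then bonds to the ketene carbon in a thermal disrotatory 6π electrocyclisation, which closes the six-membered carbocycle of ring B and forms C4a′–C5′; the resulting dienone 8 enolises at once to the hydroquinone 9. The closest known reaction type is the Moore rearrangement of 4-alkenyl-4-hydroxycyclobutenones made from squarate esters and alkenyllithiums, which is established for lithiated cyclic enol ethers. No stereocentre is created: the carbinol centre of 6 is destroyed in the ring opening, so both epimers converge, and the transient C4a′ centre of 8 vanishes on aromatisation. The step needs outward rotation of the hydroxyl, which is intrinsic to oxygen donors on cyclobutenones, and closure at the only alkene terminus available, pyran C5, which carries the hydrogen required for tautomerisation. C4′ is outside the reacting π system and no acid or base is added, so its configuration and the acetal should survive under neutral, degassed conditions. All six ring B carbons arrive with their final substituent, with the C5′ and C8′ oxygens para.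

Step 4
Reactants: 9 (2S,4R)-2-ethoxy-6,7-dimethoxy-4-(4-methoxyphenyl)-3,4-dihydro-2H-chromene-5,8-diol
Product: 10 (2S,4R)-2-ethoxy-5,6,7,8-tetramethoxy-4-(4-methoxyphenyl)-3,4-dihydro-2H-chromene
Conditions: MeI (6 equiv), K2CO3 (6 equiv), DMF, Ar, rt → 40 °C
Reagents that add atoms: iodomethane, CI
Why: Williamson O-methylation of both phenols under argon turns the oxidation-prone hydroquinone into a robust tetramethyl ether; the acetal is stable to base and no stereocentre is involved.

Step 5
Reactants: 10 (2S,4R)-2-ethoxy-5,6,7,8-tetramethoxy-4-(4-methoxyphenyl)-3,4-dihydro-2H-chromene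
Product: 11 (4R)-5,6,7,8-tetramethoxy-4-(4-methoxyphenyl)-3,4-dihydro-2H-chromen-2-ol (both anomers)
Conditions: 1 M aq HCl, THF, 45 °C
Reagents that add atoms: water, O
Why: Acid-catalysed hydrolysis of the mixed aryl alkyl acetal through the cyclic oxocarbenium ion gives the lactol; C4 has no pathway for epimerisation under these conditions.

Step 6
Reactants: 11 (4R)-5,6,7,8-tetramethoxy-4-(4-methoxyphenyl)-3,4-dihydro-2H-chromen-2-ol
Product: 12 (4R)-5,6,7,8-tetramethoxy-4-(4-methoxyphenyl)-3,4-dihydro-2H-chromen-2-one
Conditions: (n-Pr4N)RuO4 (5 mol %), N-methylmorpholine N-oxide (1.5 equiv), 4 Å MS, CH2Cl2, rt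
Reagents that add atoms: none
Why: Ley–Griffith oxidation of a lactol to the lactone; the catalytic perruthenate should not attack the fully etherified arene and no stereocentre is touched.

Step 7
Reactants: 12 (4R)-5,6,7,8-tetramethoxy-4-(4-methoxyphenyl)-3,4-dihydro-2H-chromen-2-one; 13 allyl bromide
Product: 15 (3S,4R)-3-allyl-5,6,7,8-tetramethoxy-4-(4-methoxyphenyl)-3,4-dihydro-2H-chromen-2-one, via lithium enolate 14 (not isolated)
Conditions: LiN(i-Pr)2 (1.1 equiv), THF, −78 °C; 13 (2 equiv), DMPU, −78 → −40 °C
Reagents that add atoms: none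
Why: Alkylation of a lactone lithium enolate: the C4 aryl group, held pseudoaxial by the peri C5 methoxy group, shields one face of 14, so 13 enters anti to it and the 3,4-trans lactone forms. Only the C–C bond matters here, since C3 is reset in step 8.

Step 8
Reactants: 15 (3S,4R)-3-allyl-5,6,7,8-tetramethoxy-4-(4-methoxyphenyl)-3,4-dihydro-2H-chromen-2-one
Product: 17 (3R,4R)-3-allyl-5,6,7,8-tetramethoxy-4-(4-methoxyphenyl)-3,4-dihydro-2H-chromen-2-one, via lithium enolate 16 (not isolated)
Conditions: LiN(i-Pr)2 (1.3 equiv), THF, −78 → −40 °C; 2,6-di-tert-butyl-4-methylphenol (3 equiv), THF, −78 °C; aq NH4Cl, −78 °C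
Reagents that add atoms: none
Why: Deprotonation to the planar enolate 16 and kinetic protonation by the hindered phenol from the face opposite the C4 aryl group put the new hydrogen trans to the aryl and leave the allyl group cis (3R,4R). Cold work-up prevents equilibration to the more stable trans isomer.

Step 9
Reactants: 17 (3R,4R)-3-allyl-5,6,7,8-tetramethoxy-4-(4-methoxyphenyl)-3,4-dihydro-2H-chromen-2-one
Product: 19 2-[(3R,4R)-5,6,7,8-tetramethoxy-4-(4-methoxyphenyl)-2-oxo-3,4-dihydro-2H-chromen-3-yl]acetaldehyde, via ozonide 18 (not isolated)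
Conditions: O3, CH2Cl2, −78 °C (Sudan Red 7B end point); PPh3 (1.5 equiv), −78 °C → rt
Reagents that add atoms: ozone, [O-][O+]=O
Why: Ozonolysis with reductive work-up; the monosubstituted alkene is consumed far faster at −78 °C than the fully substituted ring B or the anisyl ring, and the dye marks the end point. The neutral, anhydrous conditions leave the cis C3 centre and the aryl ester untouched.

Step 10
Reactants: 20 2-hydroxy-4,6-dimethoxybenzaldehyde; 21 4-methoxyphenylmagnesium bromide
Product: 23 2-[hydroxy(4-methoxyphenyl)methyl]-3,5-dimethoxyphenol (racemic), via magnesium phenoxide 22 (not isolated)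
Conditions: 21 (2.3 equiv), THF, 0 °C → rt; aq NH4Cl
Reagents that add atoms: none
Why: Grignard addition: the first equivalent forms phenoxide 22 and the second adds to the chelated aldehyde. The carbinol centre is racemic and becomes trigonal later.

Step 11
Reactants: 23 2-[hydroxy(4-methoxyphenyl)methyl]-3,5-dimethoxyphenol
Product: 25 2-[(4-methoxyphenyl)(4-methylbenzenesulfonyl)methyl]-3,5-dimethoxyphenol (racemic), via benzhydryl cation 24 (not isolated)
Conditions: p-TolSO2Na (1.5 equiv), HCO2H–H2O (1:1), rt
Reagents that add atoms: sodium 4-methylbenzenesulfinate, [Na+].[O-]S(=O)c1ccc(C)cc1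
Why: SN1 substitution: in the acidic medium the very electron-rich benzhydrol loses water to the cation 24, stabilised by the ortho hydroxyl, two methoxy groups and the anisyl ring, and the sulfinate captures it through sulfur. The sulfone is a storable precursor that stays intact in acid and releases the neutral o-quinone methide only under the basic conditions of step 12.

Step 12
Reactants: 19 2-[(3R,4R)-5,6,7,8-tetramethoxy-4-(4-methoxyphenyl)-2-oxo-3,4-dihydro-2H-chromen-3-yl]acetaldehyde; 25 2-[(4-methoxyphenyl)(4-methylbenzenesulfonyl)methyl]-3,5-dimethoxyphenol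
Product: 28 (3S,4R)-5,7-dimethoxy-4-(4-methoxyphenyl)-3-[(3S,4R)-5,6,7,8-tetramethoxy-4-(4-methoxyphenyl)-2-oxo-3,4-dihydro-2H-chromen-3-yl]-3,4-dihydro-2H-chromen-2-one, via o-quinone methide 26 (not isolated), via azolium enolate 27 (not isolated)
Conditions: (5aS,10bR)-2-mesityl-5a,10b-dihydro-4H,6H-indeno[2,1-b][1,2,4]triazolo[4,3-d][1,4]oxazin-2-ium tetrafluoroborate (15 mol %), 3,3′,5,5′-tetra-tert-butyl-4,4′-diphenoquinone (1.2 equiv), K2CO3 (2.5 equiv), 4 Å MS, THF, 0 °C → rt
Reagents that add atoms: none
Why: Oxidative carbene catalysis: the carbene adds to 19, the adduct is oxidised by the diphenoquinone and deprotonated to the (Z)-enolate 27, which adds through its open face to 26 (released from 25 by carbonate through 1,4-elimination of sulfinate) in an endo [4+2] or Michael–lactonisation sequence, the known route from aliphatic aldehydes and o-quinone methides to cis-3,4-disubstituted dihydrocoumarins. C3 and C4 are set together, cis by the endo transition state and in absolute sense by the aminoindanol backbone of the catalyst. C3′ should be retained because carbonate in THF does not enolise an aryl lactone at a useful rate, as is known for the equally acidic C3–H of such products.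

Step 13
Reactants: 28 (3S,4R)-5,7-dimethoxy-4-(4-methoxyphenyl)-3-[(3S,4R)-5,6,7,8-tetramethoxy-4-(4-methoxyphenyl)-2-oxo-3,4-dihydro-2H-chromen-3-yl]-3,4-dihydro-2H-chromen-2-one
Product: 29 (3S,4R)-5,7-dihydroxy-4-(4-hydroxyphenyl)-3-[(3S,4R)-5,6,7,8-tetrahydroxy-4-(4-hydroxyphenyl)-2-oxo-3,4-dihydro-2H-chromen-3-yl]-3,4-dihydro-2H-chromen-2-one
Conditions: BBr3 (24 equiv), CH2Cl2, −78 → 0 °C, Ar; ice-water; acidic, oxygen-free work-up
Reagents that add atoms: none
Why: Lewis acid cleavage of aryl methyl ethers (O-coordination, then bromide attack at methyl). The aryl ester lactones have no alkyl–oxygen bond to cleave, and low temperature without base should keep C3 and C3′ from enolising.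

## Compound list

1 | (E)-3-(4-methoxyphenyl)prop-2-enal (4-methoxycinnamaldehyde) | COc1ccc(/C=C/C=O)cc1 | starting material
2 | ethyl vinyl ether | C=COCC | starting material
3 | (2S,4S)-2-ethoxy-4-(4-methoxyphenyl)-3,4-dihydro-2H-pyran (2,4-cis) | CCO[C@@H]1C[C@H](c2ccc(OC)cc2)C=CO1 | intermediate
4 | dimethyl squarate (3,4-dimethoxycyclobut-3-ene-1,2-dione) | COC1=C(OC)C(=O)C1=O | starting material
5 | [(2S,4S)-2-ethoxy-4-(4-methoxyphenyl)-3,4-dihydro-2H-pyran-6-yl]lithium | CCO[C@@H]1C[C@H](c2ccc(OC)cc2)C=C([Li])O1 | intermediate
6 | 4-[(2S,4S)-2-ethoxy-4-(4-methoxyphenyl)-3,4-dihydro-2H-pyran-6-yl]-4-hydroxy-2,3-dimethoxycyclobut-2-en-1-one (both carbinol epimers) | CCO[C@@H]1C[C@H](c2ccc(OC)cc2)C=C(O1)C1(O)C(OC)=C(OC)C1=O | intermediate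
7 | (3Z)-4-[(2S,4S)-2-ethoxy-4-(4-methoxyphenyl)-3,4-dihydro-2H-pyran-6-yl]-4-hydroxy-2,3-dimethoxybuta-1,3-dien-1-one (dienylketene) | CCO[C@@H]1C[C@H](c2ccc(OC)cc2)C=C(O1)/C(O)=C(OC)\C(OC)=C=O | intermediate
8 | 4a-H cyclohexa-2,4-dienone tautomer of 9: 2-ethoxy-8-hydroxy-6,7-dimethoxy-4-(4-methoxyphenyl)-2,3,4,4a-tetrahydro-5H-chromen-5-one (ring centres as in 6, C4a unassigned) | CCO[C@@H]1C[C@H](c2ccc(OC)cc2)C2C(=O)C(OC)=C(OC)C(O)=C2O1 | intermediate
9 | (2S,4R)-2-ethoxy-6,7-dimethoxy-4-(4-methoxyphenyl)-3,4-dihydro-2H-chromene-5,8-diol (2,4-cis) | CCO[C@@H]1C[C@H](c2ccc(OC)cc2)c2c(O)c(OC)c(OC)c(O)c2O1 | intermediate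
10 | (2S,4R)-2-ethoxy-5,6,7,8-tetramethoxy-4-(4-methoxyphenyl)-3,4-dihydro-2H-chromene | CCO[C@@H]1C[C@H](c2ccc(OC)cc2)c2c(OC)c(OC)c(OC)c(OC)c2O1 | intermediate
11 | (4R)-5,6,7,8-tetramethoxy-4-(4-methoxyphenyl)-3,4-dihydro-2H-chromen-2-ol (both anomers) | OC1C[C@H](c2ccc(OC)cc2)c2c(OC)c(OC)c(OC)c(OC)c2O1 | intermediate
12 | (4R)-5,6,7,8-tetramethoxy-4-(4-methoxyphenyl)-3,4-dihydro-2H-chromen-2-one | O=C1C[C@H](c2ccc(OC)cc2)c2c(OC)c(OC)c(OC)c(OC)c2O1 | intermediate
13 | allyl bromide (3-bromoprop-1-ene) | C=CCBr | starting material
14 | lithium enolate of 12 | [Li]OC1=C[C@H](c2ccc(OC)cc2)c2c(OC)c(OC)c(OC)c(OC)c2O1 | intermediate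
15 | (3S,4R)-3-allyl-5,6,7,8-tetramethoxy-4-(4-methoxyphenyl)-3,4-dihydro-2H-chromen-2-one (3,4-trans) | C=CC[C@@H]1C(=O)Oc2c(OC)c(OC)c(OC)c(OC)c2[C@H]1c1ccc(OC)cc1 | intermediate
16 | lithium enolate of 15 | C=CCC1=C(O[Li])Oc2c(OC)c(OC)c(OC)c(OC)c2[C@H]1c1ccc(OC)cc1 | intermediate
17 | (3R,4R)-3-allyl-5,6,7,8-tetramethoxy-4-(4-methoxyphenyl)-3,4-dihydro-2H-chromen-2-one (3,4-cis) | C=CC[C@H]1C(=O)Oc2c(OC)c(OC)c(OC)c(OC)c2[C@H]1c1ccc(OC)cc1 | intermediate
18 | (3R,4R)-5,6,7,8-tetramethoxy-4-(4-methoxyphenyl)-3-(1,2,4-trioxolan-3-ylmethyl)-3,4-dihydro-2H-chromen-2-one (ozonide, trioxolane carbon unassigned) | O1OC(C[C@H]2C(=O)Oc3c(OC)c(OC)c(OC)c(OC)c3[C@H]2c2ccc(OC)cc2)OC1 | intermediate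
19 | 2-[(3R,4R)-5,6,7,8-tetramethoxy-4-(4-methoxyphenyl)-2-oxo-3,4-dihydro-2H-chromen-3-yl]acetaldehyde (3,4-cis) | O=CC[C@H]1C(=O)Oc2c(OC)c(OC)c(OC)c(OC)c2[C@H]1c1ccc(OC)cc1 | intermediate
20 | 2-hydroxy-4,6-dimethoxybenzaldehyde | COc1cc(O)c(C=O)c(OC)c1 | starting material
21 | 4-methoxyphenylmagnesium bromide | COc1ccc([Mg]Br)cc1 | starting material
22 | bromomagnesium 2-formyl-3,5-dimethoxyphenoxide | COc1cc(O[Mg]Br)c(C=O)c(OC)c1 | intermediate
23 | 2-[hydroxy(4-methoxyphenyl)methyl]-3,5-dimethoxyphenol (racemic) | COc1ccc(C(O)c2c(O)cc(OC)cc2OC)cc1 | intermediate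
24 | (2-hydroxy-4,6-dimethoxyphenyl)(4-methoxyphenyl)methylium (benzhydryl cation, the conjugate acid of 26; formate counter-ion not drawn) | COc1ccc([CH+]c2c(O)cc(OC)cc2OC)cc1 | intermediate
25 | 2-[(4-methoxyphenyl)(4-methylbenzenesulfonyl)methyl]-3,5-dimethoxyphenol (racemic) | Cc1ccc(cc1)S(=O)(=O)C(c1ccc(OC)cc1)c1c(O)cc(OC)cc1OC | intermediate
26 | 3,5-dimethoxy-6-[(4-methoxyphenyl)methylidene]cyclohexa-2,4-dien-1-one (o-quinone methide, alkene geometry not fixed) | O=C1C=C(OC)C=C(OC)C1=Cc1ccc(OC)cc1 | intermediate
27 | (Z)-enolate of the acyl azolium from 19 and the carbene of the (5aS,10bR) triazolium salt (zwitterion) | [O-]/C(=C\[C@H]1C(=O)Oc2c(OC)c(OC)c(OC)c(OC)c2[C@H]1c1ccc(OC)cc1)C1=[N+](c2c(C)cc(C)cc2C)N=C2N1[C@@H]1c3ccccc3C[C@@H]1OC2 | intermediate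
28 | (3S,4R)-5,7-dimethoxy-4-(4-methoxyphenyl)-3-[(3S,4R)-5,6,7,8-tetramethoxy-4-(4-methoxyphenyl)-2-oxo-3,4-dihydro-2H-chromen-3-yl]-3,4-dihydro-2H-chromen-2-one (octamethyl ether of 29) | O=C1Oc2cc(OC)cc(OC)c2[C@@H](c2ccc(OC)cc2)[C@H]1[C@H]1C(=O)Oc2c(OC)c(OC)c(OC)c(OC)c2[C@H]1c1ccc(OC)cc1 | intermediate
29 | (3S,4R)-5,7-dihydroxy-4-(4-hydroxyphenyl)-3-[(3S,4R)-5,6,7,8-tetrahydroxy-4-(4-hydroxyphenyl)-2-oxo-3,4-dihydro-2H-chromen-3-yl]-3,4-dihydro-2H-chromen-2-one | O=C1Oc2cc(O)cc(O)c2[C@@H](c2ccc(O)cc2)[C@H]1[C@H]1C(=O)Oc2c(O)c(O)c(O)c(O)c2[C@H]1c1ccc(O)cc1 | target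

## Step count and least certain steps

Total step count: 13. Longest linear sequence: 11 steps (steps 1 to 9, then 12 and 13); steps 10 and 11 prepare the ring A partner.

**Key step, step 3.** The ring expansion itself is well founded. What is most likely to go wrong is loss of the product after it forms. Hydroquinone 9 is the most electron-rich compound of the route and oxidises in air during isolation, and its phenols are acidic enough to start ionising the ethoxy acetal in hot xylene. The fallback sets out from 6 and changes the isolated species. The crude thermolysate is oxidised deliberately with Ag2O to the stable quinone (2S,4R)-2-ethoxy-6,7-dimethoxy-4-(4-methoxyphenyl)-3,4-dihydro-2H-chromene-5,8-dione F1, which is purified. F1 is then reduced with Na2S2O4 and methylated in the same flask (Me2SO4, KOH, n-Bu4NBr, THF–water), coming back to the route at 10.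

**Step 12.** This carries the largest stereochemical load. The C5 methoxy group flanks the methide carbon of 26, so neither alkene geometry is clearly preferred, and the cis outcome known for simpler o-quinone methides may erode. The resident C3′ and C4′ centres may be mismatched with the catalyst. Prolonged contact with carbonate may epimerise the cis C3′ centre. Only C4 must be set irreversibly, because C3 and C3′ can be reset from their enolates. The fallback sets out from 15 and skips step 8. Ozonolysis as in step 9 gives the configurationally robust trans aldehyde 2-[(3S,4R)-5,6,7,8-tetramethoxy-4-(4-methoxyphenyl)-2-oxo-3,4-dihydro-2H-chromen-3-yl]acetaldehyde F2. Annulation of F2 with 25, using whichever catalyst antipode places C4 as R, gives the (3S,4R,3′R,4′R) epimer of 28 F3. LiN(i-Pr)2 (2.5 equiv) at −78 °C then gives the dilithium bis-enolate of 28 F4, which erases both enolisable centres. Protonation of F4 with 2,6-di-tert-butyl-4-methylphenol from the face anti to each C4 aryl group makes both lactones cis, coming back to the route at 28.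

**Step 2.** The likely failure is competing removal of the benzylic, allylic C4–H by t-BuLi, which would racemise the centre that becomes C4′, or incomplete metalation. The fallback sets out from 3 and generates the same organolithium without a strong base meeting C4–H. Oxidation of the enol ether with (C5H5NH)[CrO3Cl] gives (4S,6S)-6-ethoxy-4-(4-methoxyphenyl)oxan-2-one F5. KN(SiMe3)2 and (PhO)2P(O)Cl convert F5 into (2S,4S)-2-ethoxy-4-(4-methoxyphenyl)-3,4-dihydro-2H-pyran-6-yl diphenyl phosphate F6. Me3SnSnMe3, Pd(PPh3)4 and LiCl convert F6 into [(2S,4S)-2-ethoxy-4-(4-methoxyphenyl)-3,4-dihydro-2H-pyran-6-yl]trimethylstannane F7. Tin–lithium exchange on F7 with MeLi at −78 °C comes back to the route at 5, which adds to 4 to give 6.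

**Step 13.** Eight ether cleavages need long exposure to a strong Lewis acid. The likely failures are epimerisation of the cis C3 and C3′ centres through enolisation of the boron-bound lactones, and oxidative loss of the tetrahydroxyarene on isolation. The fallback sets out from 28 and separates deprotection from stereocontrol. BBr3 is applied without regard to C3 and C3′, giving the octaphenol as a mixture at C3 and C3′ F8. Et3SiCl and imidazole in DMF give the octakis(triethylsilyl) ether of that mixture F9, which can be chromatographed. LiN(i-Pr)2 (2.5 equiv) gives the dilithium bis-enolate of the octakis(triethylsilyl) ether F10, and kinetic protonation as above gives the cis,cis octakis(triethylsilyl) ether of 29 F11. Acetic acid in wet THF, which cannot enolise the lactones, removes the silyl groups from F11 and comes back to the route at 29.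

**Step 8.** The likely failure is insufficient facial discrimination, or incomplete deprotonation followed by proton return from diisopropylamine that regenerates 15. The C3–H of the trans isomer lies near the carbonyl plane, which makes this plausible. The fallback sets out from 15 and replaces substrate control by reagent control on an amine-free intermediate. Enolate 16 is trapped with Me3SiCl as the silyl ketene acetal 3-allyl-5,6,7,8-tetramethoxy-4-(4-methoxyphenyl)-2-(trimethylsilyloxy)-4H-chromene F12. F12 is protonated at −78 °C in toluene by the chiral Brønsted acid formed from SnCl4 and the 1,1′-bi-2-naphthol antipode that reinforces the substrate bias, coming back to the route at 17. The step 12 fallback also removes the dependence on this step.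

## Further compounds

F1 | step 3 | (2S,4R)-2-ethoxy-6,7-dimethoxy-4-(4-methoxyphenyl)-3,4-dihydro-2H-chromene-5,8-dione | CCO[C@@H]1C[C@H](c2ccc(OC)cc2)C2=C(O1)C(=O)C(OC)=C(OC)C2=O
F2 | step 12 | 2-[(3S,4R)-5,6,7,8-tetramethoxy-4-(4-methoxyphenyl)-2-oxo-3,4-dihydro-2H-chromen-3-yl]acetaldehyde (3,4-trans) | O=CC[C@@H]1C(=O)Oc2c(OC)c(OC)c(OC)c(OC)c2[C@H]1c1ccc(OC)cc1
F3 | step 12 | (3S,4R,3′R,4′R) epimer of 28 | O=C1Oc2cc(OC)cc(OC)c2[C@@H](c2ccc(OC)cc2)[C@H]1[C@@H]1C(=O)Oc2c(OC)c(OC)c(OC)c(OC)c2[C@H]1c1ccc(OC)cc1
F4 | step 12 | dilithium bis-enolate of 28 | [Li]OC1=C(C2=C(O[Li])Oc3c(OC)c(OC)c(OC)c(OC)c3[C@H]2c2ccc(OC)cc2)[C@H](c2ccc(OC)cc2)c2c(OC)cc(OC)cc2O1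
F5 | step 2 | (4S,6S)-6-ethoxy-4-(4-methoxyphenyl)oxan-2-one | CCO[C@@H]1C[C@H](c2ccc(OC)cc2)CC(=O)O1
F6 | step 2 | (2S,4S)-2-ethoxy-4-(4-methoxyphenyl)-3,4-dihydro-2H-pyran-6-yl diphenyl phosphate | CCO[C@@H]1C[C@H](c2ccc(OC)cc2)C=C(OP(=O)(Oc2ccccc2)Oc2ccccc2)O1
F7 | step 2 | [(2S,4S)-2-ethoxy-4-(4-methoxyphenyl)-3,4-dihydro-2H-pyran-6-yl]trimethylstannane | CCO[C@@H]1C[C@H](c2ccc(OC)cc2)C=C([Sn](C)(C)C)O1
F8 | step 13 | octaphenol of the constitution of 29 with (4R,4′R) fixed and C3, C3′ as a mixture | O=C1Oc2cc(O)cc(O)c2[C@@H](c2ccc(O)cc2)C1C1C(=O)Oc2c(O)c(O)c(O)c(O)c2[C@H]1c1ccc(O)cc1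
F9 | step 13 | octakis(triethylsilyl) ether of F8 (C3, C3′ as a mixture) | O=C1Oc2cc(O[Si](CC)(CC)CC)cc(O[Si](CC)(CC)CC)c2[C@@H](c2ccc(O[Si](CC)(CC)CC)cc2)C1C1C(=O)Oc2c(O[Si](CC)(CC)CC)c(O[Si](CC)(CC)CC)c(O[Si](CC)(CC)CC)c(O[Si](CC)(CC)CC)c2[C@H]1c1ccc(O[Si](CC)(CC)CC)cc1
F10 | step 13 | dilithium bis-enolate of F9 | [Li]OC1=C(C2=C(O[Li])Oc3c(O[Si](CC)(CC)CC)c(O[Si](CC)(CC)CC)c(O[Si](CC)(CC)CC)c(O[Si](CC)(CC)CC)c3[C@H]2c2ccc(O[Si](CC)(CC)CC)cc2)[C@H](c2ccc(O[Si](CC)(CC)CC)cc2)c2c(O[Si](CC)(CC)CC)cc(O[Si](CC)(CC)CC)cc2O1
F11 | step 13 | octakis(triethylsilyl) ether of 29 (3,4-cis and 3′,4′-cis) | O=C1Oc2cc(O[Si](CC)(CC)CC)cc(O[Si](CC)(CC)CC)c2[C@@H](c2ccc(O[Si](CC)(CC)CC)cc2)[C@H]1[C@H]1C(=O)Oc2c(O[Si](CC)(CC)CC)c(O[Si](CC)(CC)CC)c(O[Si](CC)(CC)CC)c(O[Si](CC)(CC)CC)c2[C@H]1c1ccc(O[Si](CC)(CC)CC)cc1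
F12 | step 8 | (4R)-3-allyl-5,6,7,8-tetramethoxy-4-(4-methoxyphenyl)-2-(trimethylsilyloxy)-4H-chromene | C=CCC1=C(O[Si](C)(C)C)Oc2c(OC)c(OC)c(OC)c(OC)c2[C@H]1c1ccc(OC)cc1
A1 | alternative 1 | [all-trans-3,4-bis(4-methoxyphenyl)cyclobutane-1,2-diyl]bis[(1-methyl-1H-imidazol-2-yl)methanone] | O=C(c1nccn1C)[C@H]1[C@H](c2ccc(OC)cc2)[C@@H](c2ccc(OC)cc2)[C@@H]1C(=O)c1nccn1C
A2 | alternative 1 | (E)-3-(4-methoxyphenyl)-1-(1-methyl-1H-imidazol-2-yl)prop-2-en-1-one | COc1ccc(/C=C/C(=O)c2nccn2C)cc1
A3 | alternative 2 | 5,7,5′,6′,7′,8′-hexa-O-methyl ether of 29 | O=C1Oc2cc(OC)cc(OC)c2[C@@H](c2ccc(O)cc2)[C@H]1[C@H]1C(=O)Oc2c(OC)c(OC)c(OC)c(OC)c2[C@H]1c1ccc(O)cc1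
A4 | alternative 2 | 3,5-dimethoxy-2-[(4-oxocyclohexa-2,5-dien-1-ylidene)methyl]phenyl 2,3,4,5-tetramethoxy-6-[(4-oxocyclohexa-2,5-dien-1-ylidene)methyl]phenyl butanedioate | O=C(CCC(=O)Oc1c(OC)c(OC)c(OC)c(OC)c1C=C1C=CC(=O)C=C1)Oc1cc(OC)cc(OC)c1C=C1C=CC(=O)C=C1
A5 | alternative 3 | dimethyl (4R)-5,7-dihydroxy-4-(4-methoxyphenyl)-2-oxochromane-6,8-dicarboxylate | O=C1C[C@H](c2ccc(OC)cc2)c2c(O)c(C(=O)OC)c(O)c(C(=O)OC)c2O1
A6 | alternative 3 | methyl (3S)-5-chloro-4-(chlorocarbonyl)-3-(4-methoxyphenyl)-5-oxopentanoate | COC(=O)C[C@H](c1ccc(OC)cc1)C(C(=O)Cl)C(=O)Cl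
A7 | alternative 3 | dimethyl 3-oxopentanedioate (dimethyl acetonedicarboxylate) | COC(=O)CC(=O)CC(=O)OC
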